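The constants used here are made up; the result is computed.

Over 30 min at constant temperature, solid Z feeds E into a closed flask while X feeds L.

    J → E (k1 = 0.0192 s⁻¹)
    X → L (k2 = 0.0236 s⁻¹)
    E + L → E.L (k3 = 13.8 L mol⁻¹ s⁻¹)
    Z ⇌ J, rate k4*(cs4 - [J]) while solid is left; crystals form when [J] > cs4 (cs4 = 4.2 mM, k4 = 0.00691 s⁻¹)
    2 L → L2 (k5 = 12.0 L mol⁻¹ s⁻¹)

Z 15 mM; X 1.10 equiv; time 30 min

- the E.L standing at 30 min, as a percentage of the Z charged
- the change that raises the amount of E.L at 30 min, in percent of the Z charged most ("none" if none brings more than 2 percentage points) (Sunday's / Friday's / Wednesday's / none)
- amount of E.L at 30 min, in percent of the Z charged, after Friday's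

- Sunday's: doubling the solubility in step 4, all else as stated
- Friday's: doubling the dissolution coefficient of step 4, all else as stated
- Wednesday's: doubling the amount of X, all else as stated

- two of one species on the left: rate k times its square, two consumed each time
- given per volume of solution although it is solid: Z
- at the start none of Z is in solution
- run time (flask): 30 min

Z is the smaller charge, so the ledger follows Z. Z passes through J to E, and E then stands either free or as E.L, so the books close on these two.

The first entry is the feed. After a delay of 0.638 min, while J builds up, E arrives at 0.0854 min⁻¹ of the charge while solid is left.

The second entry is capture. At the start X supplies L faster than E arrives, by a factor of 18.2. So pairing into L2 is reckoned as the main loss of L, which is held where the supply from X meets pairing, and L decays with a time constant of 1.41 min. Summed over that decay, the capture dose from the start is 4.71. The catch time 2.19 min is the moment when the dose still ahead of a fresh E falls to one. E made before it counts as caught, and E made after it counts as free.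

The books then close in this reckoning at 13.2% E.L, with 86.8% E. Friday's gives 22.7%, Wednesday's 17.4% and Sunday's 26.5%, so Sunday's leads.

The forecast gave 15% (range 13% to 17%), Sunday's and 19.5% after Friday's, holding that “The solid acts as a slow feed”, and this reckoning stands lower on the first figure and higher on the last.

The flask gives 14.2% E.L and 85.8% E, Sunday's with a gain of 7.4 percentage points, and 19.9% after Friday's, below this reckoning.

At 0.490 min this flask's pairing uses L 41 times as fast as capture does. Read back through the feed, the E.L of this flask corresponds to a catch time of 2.30 min, against 2.19 min reckoned.

In the neighbour flask with 0.280 equiv of X, the dose is 2.38 and the catch time 1.22 min, which gives 4.99% E.L. That flask gives 8.24% E.L and 91.8% E, so its E.L stands higher than this reckoning.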